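Apart from the different oxidation levels of C7 and C7', the target is almost symmetric: the tetrahydrofuran carbons C8 and C8' (ring oxygen flanked by the CH2 groups C9 and C9') each carry one exocyclic carbon, and these two carbons, C7 and C7', bear identical 4-hydroxy-3,5-dimethoxyphenyl rings. The route rests on cutting the C7'–aryl bond back to meso cis-tetrahydrofuran-3,4-dicarboxylic anhydride, whose mirror-related carbonyl carbons are the future C7 and C7'. One ligand-controlled, rhodium-catalysed aryl transfer from an arylzinc breaks that symmetry, opens the anhydride and delivers a cis keto acid with both ring stereocentres defined. Its precursors are the bicyclic meso anhydride and a silyl-protected 4-bromo-2,6-dimethoxyphenol.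

Key step: step 5

Remark: lignan numbering is used (C7/C7' benzylic, C8/C8' ring CH, C9/C9' ring CH2; the unprimed half carries the carbinol) and Ar stands for 3,5-dimethoxy-4-(triisopropylsilyloxy)phenyl; it is assumed that the hand of the phosphoramidite ligand leading to acid 9 is fixed in a first small-scale run, because the sense of induction on this oxygen-containing anhydride cannot be predicted with certainty.

**Route**

Step 1
Reactants: 1 diethyl furan-3,4-dicarboxylate
Product: 2 diethyl cis-tetrahydrofuran-3,4-dicarboxylate (meso)
Conditions: H2 (50 bar), 5% Rh/C, EtOH, 50 °C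
Reagents that add atoms: none
Why: Heterogeneous catalytic hydrogenation of the furan adds all hydrogen from the metal-bound face, so the cis diester should dominate, and a trans impurity is tolerable because step 3 converges on the cis anhydride.

Step 2
Reactants: 2 diethyl cis-tetrahydrofuran-3,4-dicarboxylate
Product: 3 cis-tetrahydrofuran-3,4-dicarboxylic acid
Conditions: 2 M HCl (aq), reflux; evaporate to dryness
Reagents that add atoms: water, O
Why: Acid-catalysed ester hydrolysis frees the very water-soluble diacid, which should then be obtained salt-free by evaporation instead of by extraction from brine.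

Step 3
Reactants: 3 cis-tetrahydrofuran-3,4-dicarboxylic acid
Product: 4 meso cis-tetrahydrofuran-3,4-dicarboxylic anhydride (cis-tetrahydro-1H,3H-furo[3,4-c]furan-1,3-dione)
Conditions: Ac2O, reflux; remove AcOH/Ac2O in vacuo; recrystallise from dry toluene
Reagents that add atoms: none
Why: Dehydrative cyclisation through the mixed anhydride; only a cis diacid can close the five-membered anhydride and hot acetic anhydride epimerises trans diacid via its enolisable mixed anhydride, so a single meso compound should result.

Step 4
Reactants: 5 4-bromo-2,6-dimethoxyphenol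
Product: 6 (4-bromo-2,6-dimethoxyphenoxy)triisopropylsilane
Conditions: TIPSCl, imidazole, DMF, rt → 40 °C
Reagents that add atoms: triisopropylsilyl chloride (TIPSCl), CC(C)[Si](Cl)(C(C)C)C(C)C
Why: O-Silylation of the phenol (silyl ether protection); the bulky silyl group, shielded further by the two methoxy groups, should survive organolithium, organozinc and organomagnesium formation, hydride, hydrogenolysis and amidine base, yet leave with fluoride in the last step.

Step 5
Reactants: 4 meso cis-tetrahydrofuran-3,4-dicarboxylic anhydride; 6 (4-bromo-2,6-dimethoxyphenoxy)triisopropylsilane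
Product: 9 (3S,4R)-cis-4-(Ar-carbonyl)tetrahydrofuran-3-carboxylic acid, via aryllithium 7 (not isolated), via arylzinc triflate 8 (not isolated)
Conditions: 6, n-BuLi, THF, −78 °C; Zn(OTf)2, −78 °C → rt; then 4, [Rh(cod)Cl]2 (cat.), TADDOL-derived phosphoramidite 6-(dimethylamino)-2,2-dimethyl-4,4,8,8-tetraphenyltetrahydro-1,3-dioxolo[4,5-e][1,3,2]dioxaphosphepine (cat., enantiomer as in the remark), THF, 50 °C; cold 1 M HCl work-up
Reagents that add atoms: none
Why: The catalytic cycle should begin with oxidative addition of the phosphoramidite-bound monovalent rhodium to one C(acyl)–O bond of anhydride 4, continue with aryl transfer from zinc to the resulting acyl rhodium carboxylate (trivalent rhodium) and end with C–C reductive elimination, which releases the C7'–aryl ketone as its zinc carboxylate; a carboxylate cannot re-enter the cycle, so only one aryl group is introduced. The closest known reaction type is the enantioselective desymmetrising cross-coupling of meso succinic-type cyclic anhydrides with arylzinc reagents made in situ from aryllithiums, which gives cis γ-keto acids; anhydride 4 with this aryl group is a new substrate pair within that reaction. No ring is closed: the anhydride ring is opened and the tetrahydrofuran ring is untouched. The two ring stereocentres are differentiated rather than created, their cis relationship being inherited from the ring fusion of 4 and their absolute configuration (3S,4R) being decided by the ligand, which selects the carbonyl that becomes C7'. The step therefore needs only enantiotopic-group selectivity, which the substrate secures because its two carbonyls are related by a mirror plane and differ solely in their fit to the chiral catalyst, while the aryl partner is unhindered (H at both positions next to zinc). β-Elimination of the ring oxygen is stereoelectronically hampered because the endocyclic C–O bond lies nearly orthogonal to the acyl or enolate π system (it would be a retro-5-endo-trig opening), and 9 is worked up cold, kept from base and reduced at once because epimerisation α to the ketone would lower the final enantiopurity.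

Step 6
Reactants: 9 (3S,4R)-cis-4-(Ar-carbonyl)tetrahydrofuran-3-carboxylic acid
Product: 11 (3aR,6aS)-3-Ar-tetrahydro-1H,3H-furo[3,4-c]furan-1-one (cis-fused benzylic lactone; both C3 epimers), via hydroxy acid 10 (not isolated)
Conditions: NaBH4, CeCl3·7H2O, MeOH, −40 → 0 °C; concentrate; EtOAc/1 M HCl, rt; NaHCO3 wash
Reagents that add atoms: none
Why: Cerium-buffered borohydride reduction (Luche conditions) of the aryl ketone is fast and only weakly basic, the cis γ-hydroxy acid lactonises on acidification, and material that had epimerised to trans cannot readily close a trans-fused bicycle and is washed out as carboxylate, which safeguards enantiopurity; the new benzylic centre is irrelevant because it becomes CH2 in step 7.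

Step 7
Reactants: 11 cis-fused benzylic lactone
Product: 12 (3S,4R)-cis-4-(Ar-methyl)tetrahydrofuran-3-carboxylic acid
Conditions: H2 (4 bar), 10% Pd/C, EtOAc/AcOH, 40 °C
Reagents that add atoms: none
Why: Catalytic hydrogenolysis of the benzylic C–O bond of the lactone, eased by the electron-rich ring, should give the C7' methylene and the free acid with both ring stereocentres untouched, and this acid is the point at which enantiomeric purity and absolute configuration are to be checked (and raised by recrystallisation if needed).

Step 8
Reactants: 12 (3S,4R)-cis-4-(Ar-methyl)tetrahydrofuran-3-carboxylic acid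
Product: 14 (3S,4R)-cis-4-(Ar-methyl)-N-methoxy-N-methyltetrahydrofuran-3-carboxamide, via acyl imidazole 13 (not isolated)
Conditions: CDI, CH2Cl2, rt; then MeNH(OMe)·HCl, rt
Reagents that add atoms: N,O-dimethylhydroxylamine hydrochloride, Cl.CNOC
Why: Weinreb amide formation through the acyl imidazolide is mild, and any epimerisation next to the carboxyl is harmless because that centre (C8) is deliberately equilibrated in step 9.

Step 9
Reactants: 14 (3S,4R)-cis-4-(Ar-methyl)-N-methoxy-N-methyltetrahydrofuran-3-carboxamide; 6 (4-bromo-2,6-dimethoxyphenoxy)triisopropylsilane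
Product: 18 [(3R,4R)-4-(Ar-methyl)tetrahydrofuran-3-yl](Ar)methanone (trans), via aryl Grignard reagent 15 (not isolated), via magnesium hemiaminal adduct 16 (not isolated), via cis ketone 17 (not isolated)
Conditions: 6, Mg turnings (I2-activated), THF, rt → 45 °C; then 14, THF, 0 °C → rt; AcOH, 0 °C → rt; then DBU (excess), rt → 40 °C
Reagents that add atoms: none
Why: Weinreb ketone synthesis, in which the arylmagnesium bromide formed by magnesium insertion into the C–Br bond of 6 (less basic than an aryllithium and therefore less prone to enolise the amide) adds once to give a chelated tetrahedral adduct that collapses to the aryl ketone only on quenching, followed by base-mediated epimerisation of the acidic centre α to the new ketone (C8) to the more stable trans arrangement, while C8' is no longer α to a carbonyl and cannot move and ring opening by β-elimination is disfavoured for the stereoelectronic reason given in step 5.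

Step 10
Reactants: 18 [(3R,4R)-4-(Ar-methyl)tetrahydrofuran-3-yl](Ar)methanone
Product: 19 (S)-[(3R,4R)-4-(Ar-methyl)tetrahydrofuran-3-yl](Ar)methanol (bis-silyl ether of the target)
Conditions: 1-methyl-3,3-diphenyltetrahydro-1H,3H-pyrrolo[1,2-c][1,3,2]oxazaborole (the enantiomer found to give 19 in a two-run screen), BH3·SMe2, THF, −20 °C; MeOH quench
Reagents that add atoms: none
Why: Corey–Bakshi–Shibata reduction, in which the chosen oxazaborolidine enantiomer, with the aryl group as the large substituent, should deliver hydride to the face giving the (S)-carbinol, and Felkin–Anh induction from C8 (hydride anti to the more substituted ring carbon C8') points to the same face, so C7 is set by matched catalyst and substrate control.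

Step 11
Reactants: 19 bis-silyl ether of the target
Product: 20 4-{[(3R,4R)-4-[(S)-hydroxy(4-hydroxy-3,5-dimethoxyphenyl)methyl]tetrahydrofuran-3-yl]methyl}-2,6-dimethoxyphenol (CNP0257794.1)
Conditions: Bu4NF, AcOH, THF, 0 °C
Reagents that add atoms: none
Why: Fluoride-induced cleavage of both aryl silyl ethers (Si–F bond formation) under acetic acid buffering should free the two phenols without acid or base strong enough to ionise or eliminate the 4-hydroxybenzylic alcohol, so C7 is not scrambled.

**Compound list**

1 | diethyl furan-3,4-dicarboxylate | CCOC(=O)c1cocc1C(=O)OCC | starting material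
2 | diethyl cis-tetrahydrofuran-3,4-dicarboxylate (meso) | CCOC(=O)[C@H]1COC[C@H]1C(=O)OCC | intermediate
3 | cis-tetrahydrofuran-3,4-dicarboxylic acid (meso) | OC(=O)[C@H]1COC[C@H]1C(=O)O | intermediate
4 | meso cis-tetrahydrofuran-3,4-dicarboxylic anhydride | O=C1OC(=O)[C@H]2COC[C@@H]12 | intermediate
5 | 4-bromo-2,6-dimethoxyphenol | COc1cc(Br)cc(OC)c1O | starting material
6 | (4-bromo-2,6-dimethoxyphenoxy)triisopropylsilane | COc1cc(Br)cc(OC)c1O[Si](C(C)C)(C(C)C)C(C)C | intermediate
7 | [3,5-dimethoxy-4-(triisopropylsilyloxy)phenyl]lithium | COc1cc([Li])cc(OC)c1O[Si](C(C)C)(C(C)C)C(C)C | intermediate (not isolated)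
8 | [3,5-dimethoxy-4-(triisopropylsilyloxy)phenyl]zinc triflate | COc1cc([Zn]OS(=O)(=O)C(F)(F)F)cc(OC)c1O[Si](C(C)C)(C(C)C)C(C)C | intermediate (not isolated)
9 | (3S,4R)-cis-4-[3,5-dimethoxy-4-(triisopropylsilyloxy)benzoyl]tetrahydrofuran-3-carboxylic acid | COc1cc(C(=O)[C@H]2COC[C@H]2C(=O)O)cc(OC)c1O[Si](C(C)C)(C(C)C)C(C)C | intermediate
10 | (3S,4R)-cis-4-{hydroxy[3,5-dimethoxy-4-(triisopropylsilyloxy)phenyl]methyl}tetrahydrofuran-3-carboxylic acid (both carbinol epimers) | COc1cc(C(O)[C@H]2COC[C@H]2C(=O)O)cc(OC)c1O[Si](C(C)C)(C(C)C)C(C)C | intermediate (not isolated)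
11 | (3aR,6aS)-3-[3,5-dimethoxy-4-(triisopropylsilyloxy)phenyl]tetrahydro-1H,3H-furo[3,4-c]furan-1-one (cis-fused; both C3 epimers) | COc1cc(C2OC(=O)[C@@H]3COC[C@H]23)cc(OC)c1O[Si](C(C)C)(C(C)C)C(C)C | intermediate
12 | (3S,4R)-cis-4-[3,5-dimethoxy-4-(triisopropylsilyloxy)benzyl]tetrahydrofuran-3-carboxylic acid | COc1cc(C[C@H]2COC[C@H]2C(=O)O)cc(OC)c1O[Si](C(C)C)(C(C)C)C(C)C | intermediate
13 | 1-{(3S,4R)-4-[3,5-dimethoxy-4-(triisopropylsilyloxy)benzyl]tetrahydrofuran-3-carbonyl}imidazole | COc1cc(C[C@H]2COC[C@H]2C(=O)n3ccnc3)cc(OC)c1O[Si](C(C)C)(C(C)C)C(C)C | intermediate (not isolated)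
14 | (3S,4R)-cis-4-[3,5-dimethoxy-4-(triisopropylsilyloxy)benzyl]-N-methoxy-N-methyltetrahydrofuran-3-carboxamide | COc1cc(C[C@H]2COC[C@H]2C(=O)N(C)OC)cc(OC)c1O[Si](C(C)C)(C(C)C)C(C)C | intermediate
15 | [3,5-dimethoxy-4-(triisopropylsilyloxy)phenyl]magnesium bromide | COc1cc([Mg]Br)cc(OC)c1O[Si](C(C)C)(C(C)C)C(C)C | intermediate (not isolated)
16 | bromomagnesium alkoxide of the tetrahedral adduct of 15 and 14 (N-methoxy-N-methyl hemiaminal) | COc1cc(C[C@H]2COC[C@H]2C(O[Mg]Br)(N(C)OC)c3cc(OC)c(O[Si](C(C)C)(C(C)C)C(C)C)c(OC)c3)cc(OC)c1O[Si](C(C)C)(C(C)C)C(C)C | intermediate (not isolated)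
17 | [(3S,4R)-4-(Ar-methyl)tetrahydrofuran-3-yl](Ar)methanone (cis ketone) | COc1cc(C[C@H]2COC[C@H]2C(=O)c3cc(OC)c(O[Si](C(C)C)(C(C)C)C(C)C)c(OC)c3)cc(OC)c1O[Si](C(C)C)(C(C)C)C(C)C | intermediate (not isolated)
18 | [(3R,4R)-4-(Ar-methyl)tetrahydrofuran-3-yl](Ar)methanone (trans ketone) | COc1cc(C[C@H]2COC[C@@H]2C(=O)c3cc(OC)c(O[Si](C(C)C)(C(C)C)C(C)C)c(OC)c3)cc(OC)c1O[Si](C(C)C)(C(C)C)C(C)C | intermediate
19 | (S)-[(3R,4R)-4-(Ar-methyl)tetrahydrofuran-3-yl](Ar)methanol | COc1cc(C[C@H]2COC[C@@H]2[C@H](O)c3cc(OC)c(O[Si](C(C)C)(C(C)C)C(C)C)c(OC)c3)cc(OC)c1O[Si](C(C)C)(C(C)C)C(C)C | intermediate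
20 | 4-{[(3R,4R)-4-[(S)-hydroxy(4-hydroxy-3,5-dimethoxyphenyl)methyl]tetrahydrofuran-3-yl]methyl}-2,6-dimethoxyphenol | COc1cc(C[C@H]2COC[C@@H]2[C@H](O)c2cc(OC)c(O)c(OC)c2)cc(OC)c1O | target

**Step count**

Total step count: 11.
Longest linear sequence: 10 steps (from 1 through steps 1–3 and 5–11); step 4 is a one-step side branch.

**Steps most likely to fail**

Step 5. The catalyst may discriminate poorly between the two mirror-related carbonyls of the oxygen-containing anhydride, aryl transfer may be slow, or the keto acid may epimerise α to the ketone during the reaction. The fallback separates the desymmetrisation from the C–C bond formation and uses known chemistry only. It sets out from 4: alkaloid-mediated methanolysis (quinidine or quinine, whichever pseudo-enantiomer gives the needed sense; MeOH, toluene, −55 °C) opens the anhydride to the hemiester (3R,4S)-4-(methoxycarbonyl)tetrahydrofuran-3-carboxylic acid F1. Oxalyl chloride with catalytic DMF (CH2Cl2, 0 °C) converts it into the acid chloride methyl (3S,4R)-4-(chlorocarbonyl)tetrahydrofuran-3-carboxylate F2. Negishi acylation with arylzinc 8 (made from 6 as in step 5; Pd(PPh3)4 cat., THF, 0 °C) gives the keto ester methyl (3S,4R)-4-(Ar-carbonyl)tetrahydrofuran-3-carboxylate F3. Borohydride reduction under the conditions of step 6 gives the hydroxy ester methyl (3S,4R)-4-[Ar(hydroxy)methyl]tetrahydrofuran-3-carboxylate F4, which lactonises on acid treatment with loss of methanol. The fallback comes back to the route at lactone 11.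

Step 9. The arylmagnesium reagent may add slowly to the branched amide or enolise it instead, and the cis-to-trans equilibration may stop short of completion. The fallback sets out from 14: i-Bu2AlH (THF, −78 °C) reduces the amide to the aldehyde (3S,4R)-4-(Ar-methyl)tetrahydrofuran-3-carbaldehyde F5, whose easy epimerisation at C8 is harmless. Aryl Grignard reagent 15 (made from 6 as in step 9) should add cleanly to this far more electrophilic carbonyl at −78 °C to give the carbinol mixture Ar[(3S,4R)-4-(Ar-methyl)tetrahydrofuran-3-yl]methanol F6 (both C7 epimers). Oxidation with Dess–Martin periodinane gives cis ketone 17, where the fallback comes back to the route. DBU equilibration as in step 9 then gives 18, and any residual cis ketone is separated and resubmitted to DBU.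

Step 10. Facial selectivity at C7 may be poor if the oxazaborolidine does not tell the aryl group from the branched ring carbon, or reduction of the electron-rich ketone may be slow. The fallback replaces catalyst control by substrate control and sets out from 18: LiBH(s-Bu)3 (THF, −78 °C) should attack anti to C8' (Felkin–Anh), which favours the same carbinol 19, where the fallback comes back to the route. The C7 epimer (R)-[(3R,4R)-4-(Ar-methyl)tetrahydrofuran-3-yl](Ar)methanol F7 is separated by chromatography, reoxidised to 18 with Dess–Martin periodinane and recycled.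

Further compounds
F1 | step 5 | (3R,4S)-4-(methoxycarbonyl)tetrahydrofuran-3-carboxylic acid | OC(=O)[C@H]1COC[C@H]1C(=O)OC
F2 | step 5 | methyl (3S,4R)-4-(chlorocarbonyl)tetrahydrofuran-3-carboxylate | ClC(=O)[C@H]1COC[C@H]1C(=O)OC
F3 | step 5 | methyl (3S,4R)-4-[3,5-dimethoxy-4-(triisopropylsilyloxy)benzoyl]tetrahydrofuran-3-carboxylate | COc1cc(C(=O)[C@H]2COC[C@H]2C(=O)OC)cc(OC)c1O[Si](C(C)C)(C(C)C)C(C)C
F4 | step 5 | methyl (3S,4R)-4-{hydroxy[3,5-dimethoxy-4-(triisopropylsilyloxy)phenyl]methyl}tetrahydrofuran-3-carboxylate (both carbinol epimers) | COc1cc(C(O)[C@H]2COC[C@H]2C(=O)OC)cc(OC)c1O[Si](C(C)C)(C(C)C)C(C)C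
F5 | step 9 | (3S,4R)-4-[3,5-dimethoxy-4-(triisopropylsilyloxy)benzyl]tetrahydrofuran-3-carbaldehyde | COc1cc(C[C@H]2COC[C@H]2C=O)cc(OC)c1O[Si](C(C)C)(C(C)C)C(C)C
F6 | step 9 | [3,5-dimethoxy-4-(triisopropylsilyloxy)phenyl]{(3S,4R)-4-[3,5-dimethoxy-4-(triisopropylsilyloxy)benzyl]tetrahydrofuran-3-yl}methanol (both C7 epimers) | COc1cc(C[C@H]2COC[C@H]2C(O)c3cc(OC)c(O[Si](C(C)C)(C(C)C)C(C)C)c(OC)c3)cc(OC)c1O[Si](C(C)C)(C(C)C)C(C)C
F7 | step 10 | (R)-[3,5-dimethoxy-4-(triisopropylsilyloxy)phenyl]{(3R,4R)-4-[3,5-dimethoxy-4-(triisopropylsilyloxy)benzyl]tetrahydrofuran-3-yl}methanol | COc1cc(C[C@H]2COC[C@@H]2[C@@H](O)c3cc(OC)c(O[Si](C(C)C)(C(C)C)C(C)C)c(OC)c3)cc(OC)c1O[Si](C(C)C)(C(C)C)C(C)C
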